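**Plan**

- Feature used: ring A is a 5,7-dioxygenated benzene whose C6 prenyl group sits between O5 and O7 (a phenol with an alkyl group ortho and an oxygen meta, the pattern a vinylketene and a siloxyalkyne give), and its C4a–C8a edge can be supplied as the C=C bond of a dihydropyranone (ring C).
- Retrosynthesis: the two aryl silyl ethers are removed last; ring A is cut at C4a–C5, C5–C6, C7–C8 and C8–C8a into diazo ketone 15 (ring C with C4a and C8a) and prenylated siloxyalkyne 19 (C6 and C7).
- 15 is cut at the acyl–CHN2 bond (acid 13 and diazomethane), ring C at O1–C8a (cyclodehydration) and C4a–C8a (oxalate Claisen), the C4 ketone is traced to a terminal alkene (Wacker) and C2–C3 to an allylation of ring B aldehyde 3.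
- Forward: ring B aldehyde (silylation, Stille prenylation), allylation, chain extension to the 2,4-dioxo ester, closure of ring C, diazo ketone, closure of ring A with alkyne 19 (one step from ester 16), desilylation.
- Stereochemistry: the only stereocentre, C2 (S), comes from a reagent-controlled Brown allylboration of 3 (allyl to the Si face); its C–O bond is not broken afterwards.

Key step: step 11

Abbreviation: Ar = 3-(tert-butyldimethylsilyloxy)-4-methoxy-2-(3-methylbut-2-enyl)phenyl; ring atoms carry flavanone numbering (O1, C2 … C8a) unless "pyranone" is written.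

Remark: dioxo esters 9 and 10 are drawn as diketones although they should be largely enolised, and the hemiketal carbon of 11 and C4 of cyclobutenone 21 are left undefined because both become sp2.

**Step 1**
Reactants: 1 2-bromo-3-hydroxy-4-methoxybenzaldehyde
Product: 2 2-bromo-3-(tert-butyldimethylsilyloxy)-4-methoxybenzaldehyde
Conditions: TBSCl, imidazole, DMF, 23 °C
Reagents that add atoms: tert-butyldimethylsilyl chloride, CC(C)(C)[Si](C)(C)Cl
Why: Imidazole-promoted silylation of a phenol is routine even for a flanked hydroxyl, and the aryl TBS ether should survive every later step until the final fluoride treatment.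

**Step 2**
Reactants: 2 2-bromo-3-(tert-butyldimethylsilyloxy)-4-methoxybenzaldehyde
Product: 3 3-(tert-butyldimethylsilyloxy)-4-methoxy-2-(3-methylbut-2-enyl)benzaldehyde
Conditions: tributyl(3-methylbut-2-enyl)stannane, Pd(PPh3)4 (5 mol %), DMF, 95 °C
Reagents that add atoms: tributyl(3-methylbut-2-enyl)stannane, CCCC[Sn](CCCC)(CCCC)CC=C(C)C
Why: Migita–Kosugi–Stille coupling: the ortho formyl group eases oxidative addition to zerovalent palladium, the allyl group is transferred with C–C bond formation at its unsubstituted terminus to give the linear prenyl arene, and the neutral medium spares the aldehyde and the aryl silyl ether.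

**Step 3**
Reactants: 3 3-(tert-butyldimethylsilyloxy)-4-methoxy-2-(3-methylbut-2-enyl)benzaldehyde
Product: 5 (S)-1-Ar-but-3-en-1-ol, via borinate ester 4 (not isolated)
Conditions: (−)-Ipc2B(allyl), Et2O, −78 °C; then H2O2, pH 7 phosphate buffer, MeOH, 0 °C
Reagents that add atoms: (−)-B-allyldiisopinocampheylborane, C=CCB([C@@H]1C[C@@H]2C[C@H]([C@H]1C)C2(C)C)[C@@H]1C[C@@H]2C[C@H]([C@H]1C)C2(C)C
Why: Brown asymmetric allylboration through a chair-like six-membered transition state: the isopinocampheyl groups of the reagent derived from (+)-α-pinene direct the allyl group to the Si face of the aryl aldehyde, which sets C2 with the S configuration of the target, and the buffered peroxide work-up leaves the aryl silyl ether and the prenyl alkene alone.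

**Step 4**
Reactants: 5 (S)-1-Ar-but-3-en-1-ol
Product: 6 (S)-triethyl[(1-Ar-but-3-enyl)oxy]silane
Conditions: Et3SiCl, imidazole, DMF, 0 → 23 °C
Reagents that add atoms: chlorotriethylsilane, CC[Si](Cl)(CC)CC
Why: Standard silylation of a secondary alcohol; the triethylsilyl ether blocks retro-aldol and elimination pathways in steps 5 and 6 and can later be removed by mild acid without touching the aryl TBS ether.

**Step 5**
Reactants: 6 (S)-triethyl[(1-Ar-but-3-enyl)oxy]silane
Product: 7 (S)-4-Ar-4-(triethylsilyloxy)butan-2-one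
Conditions: PdCl2 (10 mol %), Cu(OAc)2 (20 mol %), O2 (1 atm), DMA/H2O (7:1), 23 °C
Reagents that add atoms: water, O
Why: Tsuji–Wacker oxidation: Markovnikov hydroxypalladation by divalent palladium converts the monosubstituted alkene into the methyl ketone, whereas the trisubstituted prenyl alkene coordinates too weakly to compete, and Cu(OAc)2 as co-oxidant keeps the medium from becoming acidic enough to cleave the silyl ethers.

**Step 6**
Reactants: 7 (S)-4-Ar-4-(triethylsilyloxy)butan-2-one
Product: 9 prop-2-enyl (S)-6-Ar-2,4-dioxo-6-(triethylsilyloxy)hexanoate, via lithium enolate 8 (not isolated)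
Conditions: LiN(SiMe3)2, THF, −78 °C; then diallyl oxalate, −78 → −20 °C; AcOH
Reagents that add atoms: diallyl oxalate, C=CCOC(=O)C(=O)OCC=C
Why: Crossed Claisen condensation: the bulky amide base removes a methyl proton at −78 °C (kinetic enolate, no β-elimination of the silyloxy group), the enolate acylates the non-enolisable oxalate, and the liberated allyloxide converts the product into its stabilised enolate, which stops further reaction.

**Step 7**
Reactants: 9 prop-2-enyl (S)-6-Ar-2,4-dioxo-6-(triethylsilyloxy)hexanoate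
Product: 12 prop-2-enyl (S)-2-Ar-4-oxo-3,4-dihydro-2H-pyran-6-carboxylate, via hydroxy dioxo ester 10 (not isolated), via cyclic hemiketal 11 (not isolated)
Conditions: TsOH·H2O (0.3 equiv), CH2Cl2, 0 → 23 °C
Reagents that add atoms: none
Why: Classical cyclodehydration of a δ-hydroxy 1,3-dicarbonyl compound to a 2,3-dihydro-4H-pyran-4-one: acid removes the triethylsilyl group, the hydroxyl adds to the ketone next to the ester (six-membered hemiketal) and water is lost through the enol of the ring ketone, while the carbinol C–O bond is never broken, so that C2 keeps its configuration.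

**Step 8**
Reactants: 12 prop-2-enyl (S)-2-Ar-4-oxo-3,4-dihydro-2H-pyran-6-carboxylate
Product: 13 (S)-2-Ar-4-oxo-3,4-dihydro-2H-pyran-6-carboxylic acid
Conditions: Pd(PPh3)4 (5 mol %), TolSO2Na, THF/MeOH, 23 °C; then cold 0.5 M HCl (work-up)
Reagents that add atoms: none
Why: Tsuji–Trost deallylation: zerovalent palladium ionises the allyl ester and the soft sulfinate captures the allyl complex, so the acid is freed without hydroxide or amine that could open the vinylogous ester by conjugate addition or β-elimination.

**Step 9**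
Reactants: 13 (S)-2-Ar-4-oxo-3,4-dihydro-2H-pyran-6-carboxylic acid
Product: 15 (S)-2-Ar-6-(diazoacetyl)-2,3-dihydro-4H-pyran-4-one, via mixed carbonic anhydride 14 (not isolated)
Conditions: iBuOCOCl, N-methylmorpholine, THF, −20 °C; then CH2N2, Et2O, −20 → 0 °C
Reagents that add atoms: diazomethane, C=[N+]=[N-]
Why: First stage of an Arndt–Eistert sequence: diazomethane is acylated by the mixed carbonic anhydride at the more electrophilic acyl carbonyl and the carbonate leaving group takes up the proton, so that no HCl arises, while low temperature and a small excess of diazomethane should keep dipolar cycloaddition to the donor-substituted C=C bond from competing.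

**Step 10**
Reactants: 16 ethyl 4-methylpent-3-enoate
Product: 19 triisopropyl[(5-methylhex-4-en-1-ynyl)oxy]silane, via dibromo enolate 17 (not isolated), via lithium ynolate 18 (not isolated)
Conditions: CH2Br2, lithium 2,2,6,6-tetramethylpiperidide (2.2 equiv), THF, −78 °C, then 16; n-BuLi, −78 → 25 °C; iPr3SiCl, −78 → 25 °C
Reagents that add atoms: dibromomethane, BrCBr; chlorotriisopropylsilane, CC(C)[Si](Cl)(C(C)C)C(C)C
Why: Kowalski ester homologation stopped at the ynolate: LiCHBr2 adds to the ester carbonyl faster than it deprotonates the α-position, the derived dibromo enolate undergoes bromine–lithium exchange and 1,2-shift of the prenyl CH2 group to give the ynolate, and the bulky silyl chloride reacts at oxygen to give the siloxyalkyne.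

**Step 11**
Reactants: 15 (S)-2-Ar-6-(diazoacetyl)-2,3-dihydro-4H-pyran-4-one; 19 triisopropyl[(5-methylhex-4-en-1-ynyl)oxy]silane
Product: 23 (S)-2-Ar-5-hydroxy-6-(3-methylbut-2-enyl)-7-(triisopropylsilyloxy)chroman-4-one, via vinylketene 20 (not isolated), via vinylcyclobutenone 21 (not isolated), via dienylketene 22 (not isolated)
Conditions: 19 (2 equiv), hν (405 nm LEDs), degassed ClCH2CH2Cl, 20 °C; then 80 °C (dark)
Reagents that add atoms: none
Why: Light absorbed by the diazo ketone of 15 expels N2 and the Wolff shift moves the ring carbon C8a (pyranone C6) from the acyl to the diazo carbon, giving vinylketene 20 (C4a=C8a–C8H=C5=O), whose electrophilic ketene carbon C5 takes the nucleophilic, prenyl-bearing carbon of 19 while C8 bonds to the siloxy carbon in a [2+2] cycloaddition that gives 4-vinylcyclobutenone 21. Strain-driven 4π electrocyclic opening of the C5–C8 bond (light or 80 °C) gives dienylketene 22, and ring A closes by thermal disrotatory 6π electrocyclisation between C5 and C4a, after which the cyclohexadienone tautomerises to the 5-phenol, held by its hydrogen bond to the C4 carbonyl. The closest known reaction type is the photochemical Wolff/vinylketene benzannulation of α,β-unsaturated α′-diazo ketones with siloxyalkynes (Danheiser benzannulation), which delivers resorcinol monosilyl ethers with this ortho-alkyl, meta-siloxy pattern; here the alkene partner is the C=C bond of a dihydropyranone. No stereocentre is created and C2 lies outside the reacting π system, so the S configuration from step 3 should be carried through. Regioselectivity is needed in the [2+2] step and is secured by the polarisation of the siloxyalkyne, so that prenyl can only arrive at C6 between O5 and O7; chemoselectivity is needed against enone photochemistry and ketene–alkene addition and is sought by irradiating at 405 nm, in the long-wavelength diazo band outside the main enone absorption, and by the excess of the far more nucleophilic alkyne.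

**Step 12**
Reactants: 23 (S)-2-Ar-5-hydroxy-6-(3-methylbut-2-enyl)-7-(triisopropylsilyloxy)chroman-4-one
Product: 24 (S)-5,7-dihydroxy-2-[3-hydroxy-4-methoxy-2-(3-methylbut-2-enyl)phenyl]-6-(3-methylbut-2-enyl)chroman-4-one (CNP0306216.1)
Conditions: Bu4NF, AcOH (1:1.2), THF, 0 °C
Reagents that add atoms: none
Why: Fluoride cleaves both aryl silyl ethers, and the acetic acid buffer protonates the phenoxides as they form, so that base-induced ring opening of the flavanone to the chalcone, the only pathway that could erode C2, is suppressed and the prenyl groups are untouched.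

**Compound list**

1 | 2-bromo-3-hydroxy-4-methoxybenzaldehyde | COc1ccc(C=O)c(Br)c1O | starting material
2 | 2-bromo-3-(tert-butyldimethylsilyloxy)-4-methoxybenzaldehyde | COc1ccc(C=O)c(Br)c1O[Si](C)(C)C(C)(C)C | intermediate
3 | 3-(tert-butyldimethylsilyloxy)-4-methoxy-2-(3-methylbut-2-enyl)benzaldehyde | COc1ccc(C=O)c(CC=C(C)C)c1O[Si](C)(C)C(C)(C)C | intermediate
4 | (S)-1-Ar-but-3-enyl diisopinocampheylborinate (isopinocampheyl groups from (+)-α-pinene) | COc1ccc([C@H](CC=C)OB([C@@H]2C[C@@H]3C[C@H]([C@H]2C)C3(C)C)[C@@H]2C[C@@H]3C[C@H]([C@H]2C)C3(C)C)c(CC=C(C)C)c1O[Si](C)(C)C(C)(C)C | intermediate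
5 | (S)-1-[3-(tert-butyldimethylsilyloxy)-4-methoxy-2-(3-methylbut-2-enyl)phenyl]but-3-en-1-ol | COc1ccc([C@@H](O)CC=C)c(CC=C(C)C)c1O[Si](C)(C)C(C)(C)C | intermediate
6 | (S)-triethyl[(1-Ar-but-3-enyl)oxy]silane | COc1ccc([C@@H](O[Si](CC)(CC)CC)CC=C)c(CC=C(C)C)c1O[Si](C)(C)C(C)(C)C | intermediate
7 | (S)-4-Ar-4-(triethylsilyloxy)butan-2-one | COc1ccc([C@@H](O[Si](CC)(CC)CC)CC(C)=O)c(CC=C(C)C)c1O[Si](C)(C)C(C)(C)C | intermediate
8 | lithium (S)-4-Ar-4-(triethylsilyloxy)but-1-en-2-olate | COc1ccc([C@@H](O[Si](CC)(CC)CC)CC(=C)O[Li])c(CC=C(C)C)c1O[Si](C)(C)C(C)(C)C | intermediate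
9 | prop-2-enyl (S)-6-Ar-2,4-dioxo-6-(triethylsilyloxy)hexanoate | COc1ccc([C@@H](O[Si](CC)(CC)CC)CC(=O)CC(=O)C(=O)OCC=C)c(CC=C(C)C)c1O[Si](C)(C)C(C)(C)C | intermediate
10 | prop-2-enyl (S)-6-Ar-6-hydroxy-2,4-dioxohexanoate | COc1ccc([C@@H](O)CC(=O)CC(=O)C(=O)OCC=C)c(CC=C(C)C)c1O[Si](C)(C)C(C)(C)C | intermediate
11 | prop-2-enyl (6S)-6-Ar-2-hydroxy-4-oxotetrahydro-2H-pyran-2-carboxylate | COc1ccc([C@@H]2CC(=O)CC(O)(C(=O)OCC=C)O2)c(CC=C(C)C)c1O[Si](C)(C)C(C)(C)C | intermediate
12 | prop-2-enyl (S)-2-Ar-4-oxo-3,4-dihydro-2H-pyran-6-carboxylate | COc1ccc([C@@H]2CC(=O)C=C(C(=O)OCC=C)O2)c(CC=C(C)C)c1O[Si](C)(C)C(C)(C)C | intermediate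
13 | (S)-2-Ar-4-oxo-3,4-dihydro-2H-pyran-6-carboxylic acid | COc1ccc([C@@H]2CC(=O)C=C(C(=O)O)O2)c(CC=C(C)C)c1O[Si](C)(C)C(C)(C)C | intermediate
14 | (S)-2-Ar-4-oxo-3,4-dihydro-2H-pyran-6-carboxylic isobutyl carbonic anhydride | COc1ccc([C@@H]2CC(=O)C=C(C(=O)OC(=O)OCC(C)C)O2)c(CC=C(C)C)c1O[Si](C)(C)C(C)(C)C | intermediate
15 | (S)-2-[3-(tert-butyldimethylsilyloxy)-4-methoxy-2-(3-methylbut-2-enyl)phenyl]-6-(diazoacetyl)-2,3-dihydro-4H-pyran-4-one | COc1ccc([C@@H]2CC(=O)C=C(C(=O)C=[N+]=[N-])O2)c(CC=C(C)C)c1O[Si](C)(C)C(C)(C)C | intermediate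
16 | ethyl 4-methylpent-3-enoate | CCOC(=O)CC=C(C)C | starting material
17 | lithium 1,1-dibromo-5-methylhexa-1,4-dien-2-olate | [Li]OC(CC=C(C)C)=C(Br)Br | intermediate
18 | lithium 5-methylhex-4-en-1-yn-1-olate | [Li]OC#CCC=C(C)C | intermediate
19 | triisopropyl[(5-methylhex-4-en-1-ynyl)oxy]silane | CC(C)=CCC#CO[Si](C(C)C)(C(C)C)C(C)C | intermediate
20 | (S)-2-(2-Ar-4-oxo-3,4-dihydro-2H-pyran-6-yl)ethenone (vinylketene) | COc1ccc([C@@H]2CC(=O)C=C(C=C=O)O2)c(CC=C(C)C)c1O[Si](C)(C)C(C)(C)C | intermediate
21 | 4-[(S)-2-Ar-4-oxo-3,4-dihydro-2H-pyran-6-yl]-2-(3-methylbut-2-enyl)-3-(triisopropylsilyloxy)cyclobut-2-en-1-one | COc1ccc([C@@H]2CC(=O)C=C(C3C(=O)C(CC=C(C)C)=C3O[Si](C(C)C)(C(C)C)C(C)C)O2)c(CC=C(C)C)c1O[Si](C)(C)C(C)(C)C | intermediate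
22 | 4-[(S)-2-Ar-4-oxo-3,4-dihydro-2H-pyran-6-yl]-2-(3-methylbut-2-enyl)-3-(triisopropylsilyloxy)buta-1,3-dien-1-one (dienylketene) | COc1ccc([C@@H]2CC(=O)C=C(C=C(O[Si](C(C)C)(C(C)C)C(C)C)C(CC=C(C)C)=C=O)O2)c(CC=C(C)C)c1O[Si](C)(C)C(C)(C)C | intermediate
23 | (S)-2-[3-(tert-butyldimethylsilyloxy)-4-methoxy-2-(3-methylbut-2-enyl)phenyl]-5-hydroxy-6-(3-methylbut-2-enyl)-7-(triisopropylsilyloxy)chroman-4-one | COc1ccc([C@@H]2CC(=O)c3c(cc(O[Si](C(C)C)(C(C)C)C(C)C)c(CC=C(C)C)c3O)O2)c(CC=C(C)C)c1O[Si](C)(C)C(C)(C)C | intermediate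
24 | (S)-5,7-dihydroxy-2-[3-hydroxy-4-methoxy-2-(3-methylbut-2-enyl)phenyl]-6-(3-methylbut-2-enyl)chroman-4-one (CNP0306216.1) | COc1ccc([C@@H]2CC(=O)c3c(cc(O)c(CC=C(C)C)c3O)O2)c(CC=C(C)C)c1O | target

**Step count**

Total steps: 12. Longest linear sequence: 11 steps (1 to 24 through steps 1–9, 11 and 12); step 10 is the one-step branch to alkyne 19.

**Steps most likely to fail**

Step 11. After excitation the conjugated enone unit may react on its own account (enone–alkene [2+2] cycloaddition with the neighbouring ring B prenyl group, or photochemical cleavage of the benzylic C2–O1 bond), or the ketene may be lost to dimerisation before the alkyne adds. The fallback takes light out of the ring-forming event and generates the same vinylketene 20 in the dark. It sets out from 15: silver benzoate (PhCO2Ag, catalytic) in aqueous 1,4-dioxane with sonication at 20 °C should bring about the Wolff rearrangement with capture of the ketene by water to give the homologous acid, (S)-2-(2-Ar-4-oxo-3,4-dihydro-2H-pyran-6-yl)acetic acid F1. Because this vinylogous β-keto acid may decarboxylate on standing, it is converted at once with 1-chloro-N,N,2-trimethylprop-1-enylamine in CH2Cl2 at 0 °C into (S)-2-(2-Ar-4-oxo-3,4-dihydro-2H-pyran-6-yl)acetyl chloride F2. Slow addition of iPr2NEt to F2 and alkyne 19 in toluene at 0 °C should dehydrochlorinate F2 to 20, which follows the route through 21 and 22 on warming to 80 °C and comes back at 23.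

Step 7. Under the acid needed for dehydration the electron-rich benzylic C–O bond may ionise, which leads to elimination towards the styryl dioxo ester or to loss of configuration at C2. The fallback separates unmasking from dehydration and runs the dehydration under base. It sets out from 9: AcOH/THF/H2O (3:1:1) at 20 °C should remove only the triethylsilyl group, and the freed hydroxy dioxo ester 10 closes to hemiketal 11, which is now isolated. (CF3CO)2O and pyridine in CH2Cl2 at −20 °C convert 11 into the tertiary ester, prop-2-enyl (6S)-6-Ar-4-oxo-2-(trifluoroacetoxy)tetrahydro-2H-pyran-2-carboxylate F3, which loses trifluoroacetate by E1cB elimination through the enolate of the ring ketone and comes back at 12.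

Step 2. Allyl transposition during transmetalation and reductive elimination may give the branched 1,1-dimethylallyl arene, or oxidative addition into the doubly ortho-substituted C–Br bond may be too slow, so that protodestannylation takes over. The fallback replaces the cross-coupling by an aryl Grignard allylic substitution with 1-bromo-3-methylbut-2-ene. It sets out from 2: HC(OMe)3 and pyridinium p-toluenesulfonate in MeOH give the acetal, [2-bromo-3-(dimethoxymethyl)-6-methoxyphenoxy](tert-butyl)dimethylsilane F4. Magnesium insertion (Mg, LiCl, THF) gives the arylmagnesium bromide F5, which with Li2CuCl4 (3 mol %) and 1-bromo-3-methylbut-2-ene at −20 °C should substitute at the primary allylic carbon to give tert-butyl[3-(dimethoxymethyl)-6-methoxy-2-(3-methylbut-2-enyl)phenoxy]dimethylsilane F6. Pyridinium p-toluenesulfonate in wet acetone unmasks the aldehyde, and the sequence comes back at 3.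

**Further compounds**

F1 | step 11 | (S)-2-(2-Ar-4-oxo-3,4-dihydro-2H-pyran-6-yl)acetic acid | COc1ccc([C@@H]2CC(=O)C=C(CC(=O)O)O2)c(CC=C(C)C)c1O[Si](C)(C)C(C)(C)C
F2 | step 11 | (S)-2-(2-Ar-4-oxo-3,4-dihydro-2H-pyran-6-yl)acetyl chloride | COc1ccc([C@@H]2CC(=O)C=C(CC(=O)Cl)O2)c(CC=C(C)C)c1O[Si](C)(C)C(C)(C)C
F3 | step 7 | prop-2-enyl (6S)-6-Ar-4-oxo-2-(trifluoroacetoxy)tetrahydro-2H-pyran-2-carboxylate | COc1ccc([C@@H]2CC(=O)CC(OC(=O)C(F)(F)F)(C(=O)OCC=C)O2)c(CC=C(C)C)c1O[Si](C)(C)C(C)(C)C
F4 | step 2 | [2-bromo-3-(dimethoxymethyl)-6-methoxyphenoxy](tert-butyl)dimethylsilane | COc1ccc(C(OC)OC)c(Br)c1O[Si](C)(C)C(C)(C)C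
F5 | step 2 | [2-(tert-butyldimethylsilyloxy)-6-(dimethoxymethyl)-3-methoxyphenyl]magnesium bromide | COc1ccc(C(OC)OC)c([Mg]Br)c1O[Si](C)(C)C(C)(C)C
F6 | step 2 | tert-butyl[3-(dimethoxymethyl)-6-methoxy-2-(3-methylbut-2-enyl)phenoxy]dimethylsilane | COc1ccc(C(OC)OC)c(CC=C(C)C)c1O[Si](C)(C)C(C)(C)C
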